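**Plan**
1. Flavan numbering is used: upper unit rings A/C/B unprimed, lower unit rings D/F/E primed.
2. Enabling feature: C4 is a diarylmethine carbon on C4a of ring A, ortho to C8a–O1. Ring A can therefore be unmasked as the ortho-quinone methide O1=C8a–C4a=C4 with ring D already on C4.
3. Cuts, in retrosynthetic order: C2–H and C2–C1 of ring B (back to a C2 lactone); C3–C4 together with O1–C2 (methide + benzyloxyacetate enolate); C4–C6' (ring D Grignard reagent + ring A salicylaldehyde).
4. Forward: rings D, F and E come intact from (+)-gallocatechin (C8' blocked by Br, C6' iodinated and metallated). Ring A is joined at C4–C6', ring C closes in the key step, and ring B is added last.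
5. Stereochemistry: C2' and C3' come from the chiral pool. C3 comes from the chiral isothiourea and C4 from the trans-selective addition to its enolate. C2 comes from axial hydride delivery to the C2 oxocarbenium ion, anti to ring D.

Key step: step 9

Abbreviations: Bn = benzyl; TBS = tert-butyldimethylsilyl; ArD = (2R,3S)-3,5,7-tris(benzyloxy)-8-bromo-2-[3,4,5-tris(benzyloxy)phenyl]chroman-6-yl (the protected lower unit bound through C6'); HyperBTM = (2S,3R)-3-isopropyl-2-phenyl-3,4-dihydro-2H-benzo[4,5]thiazolo[3,2-a]pyrimidine, CC(C)[C@@H]1CN2c3ccccc3SC2=N[C@@H]1c1ccccc1.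

Assumption: the facial bias of (2S,3R)-HyperBTM known for aryl- and alkenylacetate enolates is taken to hold for the benzyloxyacetate enolate; if the opposite sense is found, the equally available (2R,3S) catalyst takes its place with no other change.

**Step 1**
Reactants: 1 (+)-gallocatechin
Product: 2 (2R,3S)-5,7-bis(benzyloxy)-2-[3,4,5-tris(benzyloxy)phenyl]chroman-3-ol
Conditions: BnBr (5.5 equiv), K2CO3, DMF, argon, 0 °C → rt
Reagents that add atoms: benzyl bromide, BrCc1ccccc1
Why: Williamson etherification with a carbonate base alkylates only the five acidic phenols and leaves the secondary C3' alcohol and both stereocentres untouched, as is routine for catechin-type flavan-3-ols.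

**Step 2**
Reactants: 2 (2R,3S)-5,7-bis(benzyloxy)-2-[3,4,5-tris(benzyloxy)phenyl]chroman-3-ol
Product: 3 (2R,3S)-3,5,7-tris(benzyloxy)-2-[3,4,5-tris(benzyloxy)phenyl]chroman
Conditions: NaH, BnBr, DMF, 0 °C → rt
Reagents that add atoms: benzyl bromide, BrCc1ccccc1
Why: Williamson etherification of the remaining secondary alkoxide gives a uniformly benzylated lower unit, so that a single hydrogenolysis at the end removes every protecting group and no silyl ether competes in steps 8 and 11.

**Step 3**
Reactants: 3 (2R,3S)-3,5,7-tris(benzyloxy)-2-[3,4,5-tris(benzyloxy)phenyl]chroman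
Product: 4 (2R,3S)-3,5,7-tris(benzyloxy)-8-bromo-2-[3,4,5-tris(benzyloxy)phenyl]chroman
Conditions: NBS (1.0 equiv), CH2Cl2, −78 °C → 0 °C
Reagents that add atoms: N-bromosuccinimide, O=C1CCC(=O)N1Br
Why: Electrophilic aromatic bromination of O-benzylated flavan-3-ols with one equivalent of NBS at low temperature goes to C8' of the phloroglucinol-type ring D, which leaves C6' as the only open site for the next substitution.

**Step 4**
Reactants: 4 (2R,3S)-3,5,7-tris(benzyloxy)-8-bromo-2-[3,4,5-tris(benzyloxy)phenyl]chroman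
Product: 5 (2R,3S)-3,5,7-tris(benzyloxy)-8-bromo-6-iodo-2-[3,4,5-tris(benzyloxy)phenyl]chroman
Conditions: NIS (1.1 equiv), CF3CO2H (10 mol %), CH2Cl2/MeCN, 0 °C → rt
Reagents that add atoms: N-iodosuccinimide, O=C1CCC(=O)N1I
Why: Electrophilic aromatic iodination takes the last free position of ring D (C6', activated by O5', O7' and O1'), which is more electron-rich than the free positions of ring E, and installs a halogen that exchanges with magnesium faster than the C8' bromide.

**Step 5**
Reactants: 6 3,5-bis(benzyloxy)phenol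
Product: 7 4,6-bis(benzyloxy)-2-hydroxybenzaldehyde
Conditions: MgCl2 (anhydrous), Et3N, (CH2O)n, MeCN, reflux
Reagents that add atoms: paraformaldehyde (as formaldehyde), C=O
Why: Casnati–Skattebøl ortho-formylation, in which the magnesium phenoxide delivers formaldehyde only to a carbon ortho to the free OH (the two ortho carbons are equivalent) and a second formaldehyde oxidises the benzylic alkoxide, so the para isomer open to other formylations cannot arise.

**Step 6**
Reactants: 7 4,6-bis(benzyloxy)-2-hydroxybenzaldehyde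
Product: 8 4,6-bis(benzyloxy)-2-(tert-butyldimethylsilyloxy)benzaldehyde
Conditions: TBSCl, imidazole, DMF, rt
Reagents that add atoms: tert-butyldimethylsilyl chloride, CC(C)(C)[Si](C)(C)Cl
Why: Standard silylation of the phenol removes the acidic proton and the deactivating phenoxide character of the aldehyde, so that one equivalent of the valuable Grignard reagent suffices in step 7.

**Step 7**
Reactants: 5 (2R,3S)-3,5,7-tris(benzyloxy)-8-bromo-6-iodo-2-[3,4,5-tris(benzyloxy)phenyl]chroman; 8 4,6-bis(benzyloxy)-2-(tert-butyldimethylsilyloxy)benzaldehyde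
Product: 10 [4,6-bis(benzyloxy)-2-(tert-butyldimethylsilyloxy)phenyl](ArD)methanol (carbinol epimers), via arylmagnesium chloride 9 (not isolated)
Conditions: iPrMgCl·LiCl (1.1 equiv), THF, −20 °C, 1 h; then 8 (1.2 equiv), −20 °C → rt
Reagents that add atoms: none
Why: Iodine–magnesium exchange is much faster at C6'–I than at C8'–Br, and 1,2-addition of the resulting aryl Grignard reagent to aldehyde 8 forms C4–C6' with no 6'/8' ambiguity, the carbinol centre being an epimer mixture that is erased in step 9.

**Step 8**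
Reactants: 10 [4,6-bis(benzyloxy)-2-(tert-butyldimethylsilyloxy)phenyl](ArD)methanol
Product: 12 2-[ArD(4-methylphenylsulfonyl)methyl]-3,5-bis(benzyloxy)phenol (sulfone-carbon epimers), via ortho-hydroxybenzhydrol 11 (not isolated)
Conditions: Bu4NF (1.1 equiv), AcOH (1.1 equiv), THF, 0 °C; then p-TolSO2H (3 equiv), CH2Cl2, rt
Reagents that add atoms: p-toluenesulfinic acid, Cc1ccc(cc1)S(=O)O
Why: Fluoride cleaves the only silyl ether (a shift of silicon to the carbinol oxygen during step 7 would be harmless), and the oxygen-rich benzhydrol then ionises under the acidity of the sulfinic acid and is captured at sulfur, the known SN1 sulfonylation of ortho-hydroxybenzhydrols that gives storable methide precursors.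

**Step 9**
Reactants: 12 2-[ArD(4-methylphenylsulfonyl)methyl]-3,5-bis(benzyloxy)phenol; 13 benzyloxyacetyl chloride
Product: 16 (3S,4S)-3,5,7-tris(benzyloxy)-4-ArD-chroman-2-one (3,4-trans lactone), via ortho-quinone methide 14 (not isolated), via ammonium enolate 15 (not isolated)
Conditions: Cs2CO3 (1.5 equiv), CH2Cl2, 0 °C, 30 min; then (2S,3R)-HyperBTM (20 mol %), iPr2NEt (2 equiv), 13 (1.5 equiv, slow addition), −40 °C → rt
Reagents that add atoms: none
Why: Proposed new method: Cs2CO3 removes the O1 proton of 12 and p-toluenesulfinate leaves (E1cB) to give methide 14, the 1-oxadiene O1=C8a–C4a=C4, before any acyl donor is present, so the phenol cannot be O-acylated; 13 then acylates the isothiourea, iPr2NEt turns the acyl isothiouronium ion into the (Z)-enolate 15, its α-carbon (C3) adds to C4, and the liberated phenoxide O1 attacks the acyl carbon (C2) and expels the catalyst. The closest known reaction type is the Lewis-base-catalysed Michael addition–lactonisation (formal [4+2]) of ortho-quinone methides from 2-(sulfonylmethyl)phenols with C1-ammonium or azolium enolates of arylacetic acid derivatives, and α-alkoxy ammonium enolates from alkoxyacetyl chlorides are known from catalytic ketene–imine cycloadditions; new here are their combination and a methide whose C4 aryl group bears two ortho oxygens. Ring C closes by a 6-exo-trig acyl substitution of O1 at C2 after the intermolecular C3–C4 bond formation. C3 is controlled by the catalyst: the 1,5-O···S contact holds the enolate coplanar with the heterocycle, the pseudoaxial phenyl group of the catalyst covers one face, and attack on the open face of the (Z)-enolate gives 3S. C4 follows from the relative orientation in the same transition state: the methide, reacting through the isomer with ring D turned away from O1, lies with ring A over the cationic heterocycle so that the developing phenoxide faces the positive charge, which places ring D anti to the C3 benzyloxy group (3,4-trans), and since addition to so stabilised a methide should be reversible, lactonisation drains the less strained trans adduct, which is also the thermodynamic C3 epimer. The step needs conjugate attack at C4 of a methide that is still electrophilic and no 6'/8' ambiguity: the two ortho benzyloxy groups twist ring D out of conjugation, the ring A benzyloxy groups make sulfinate loss easy under mild base, and the C4–C6' bond already exists with C8' blocked by bromine.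

**Step 10**
Reactants: 16 (3S,4S)-3,5,7-tris(benzyloxy)-4-ArD-chroman-2-one; 17 5-bromo-1,2,3-tris(benzyloxy)benzene
Product: 19 (3S,4S)-3,5,7-tris(benzyloxy)-2-[3,4,5-tris(benzyloxy)phenyl]-4-ArD-chroman-2-ol (lactol as C2 epimers in equilibrium with the open hydroxy ketone), via arylmagnesium bromide 18 (not isolated)
Conditions: 17, Mg turnings, I2 (crystal), THF, 50 °C; then 16 (18 in 1.3 equiv), THF, −40 °C → 0 °C
Reagents that add atoms: none
Why: Mono-addition of an aryl Grignard reagent to a lactone as in C-aryl glycoside synthesis, where magnesium rather than lithium avoids halogen–metal exchange at C8'–Br, the hindered donor-substituted aryl ketone released from the tetrahedral intermediate resists a second addition, and C3 and C4 are left untouched at low temperature.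

**Step 11**
Reactants: 19 (3S,4S)-3,5,7-tris(benzyloxy)-2-[3,4,5-tris(benzyloxy)phenyl]-4-ArD-chroman-2-ol
Product: 20 (2R,3S,4S)-3,5,7-tris(benzyloxy)-2-[3,4,5-tris(benzyloxy)phenyl]-4-ArD-chroman (2,3-trans-3,4-trans)
Conditions: Et3SiH (5 equiv), BF3·OEt2 (2 equiv), CH2Cl2, −78 °C → −30 °C
Reagents that add atoms: none
Why: Ionic hydrogenation of a lactol as used for C-aryl glycosides, in which the C2 oxocarbenium ion adopts the half-chair with C3–OBn and ring D pseudo-equatorial and takes hydride axially on the face anti to ring D, so ring B ends up equatorial and the 2,3-trans-2,4-cis (2R) flavan results.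

**Step 12**
Reactants: 20 (2R,3S,4S)-3,5,7-tris(benzyloxy)-2-[3,4,5-tris(benzyloxy)phenyl]-4-ArD-chroman
Product: 21 target, (2R,3S,4R)-upper and (2R,3S)-lower unit
Conditions: H2 (1 atm), Pd(OH)2/C, Et3N (1.5 equiv), THF/MeOH/H2O, rt
Reagents that add atoms: none
Why: Catalytic hydrogenolysis cleaves all twelve benzyl ethers and hydrodehalogenates C8'–Br in one operation, as is known for bromine-capped benzylated proanthocyanidins, while Et3N takes up the HBr that would endanger the acid-labile C4–C6' bond and no stereocentre is touched.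

**Compound list**
1 | (+)-gallocatechin | Oc1cc(O)c2C[C@H](O)[C@@H](c3cc(O)c(O)c(O)c3)Oc2c1 | starting material
2 | (2R,3S)-5,7-bis(benzyloxy)-2-[3,4,5-tris(benzyloxy)phenyl]chroman-3-ol | c1c(OCc5ccccc5)cc2c(c1OCc5ccccc5)C[C@H](O)[C@@H](c1cc(OCc5ccccc5)c(OCc5ccccc5)c(OCc5ccccc5)c1)O2 | intermediate
3 | (2R,3S)-3,5,7-tris(benzyloxy)-2-[3,4,5-tris(benzyloxy)phenyl]chroman | c1c(OCc5ccccc5)cc2c(c1OCc5ccccc5)C[C@H](OCc5ccccc5)[C@@H](c1cc(OCc5ccccc5)c(OCc5ccccc5)c(OCc5ccccc5)c1)O2 | intermediate
4 | 8-bromo derivative of 3 | c1c(OCc5ccccc5)c(Br)c2c(c1OCc5ccccc5)C[C@H](OCc5ccccc5)[C@@H](c1cc(OCc5ccccc5)c(OCc5ccccc5)c(OCc5ccccc5)c1)O2 | intermediate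
5 | 8-bromo-6-iodo derivative of 3 | Ic1c(OCc5ccccc5)c(Br)c2c(c1OCc5ccccc5)C[C@H](OCc5ccccc5)[C@@H](c1cc(OCc5ccccc5)c(OCc5ccccc5)c(OCc5ccccc5)c1)O2 | intermediate
6 | 3,5-bis(benzyloxy)phenol | Oc1cc(OCc2ccccc2)cc(OCc2ccccc2)c1 | starting material
7 | 4,6-bis(benzyloxy)-2-hydroxybenzaldehyde | O=Cc1c(O)cc(OCc2ccccc2)cc1OCc1ccccc1 | intermediate
8 | 4,6-bis(benzyloxy)-2-(tert-butyldimethylsilyloxy)benzaldehyde | O=Cc1c(O[Si](C)(C)C(C)(C)C)cc(OCc2ccccc2)cc1OCc1ccccc1 | intermediate
9 | ArD–MgCl (C6' arylmagnesium chloride, not isolated) | Cl[Mg]c1c(OCc5ccccc5)c(Br)c2c(c1OCc5ccccc5)C[C@H](OCc5ccccc5)[C@@H](c1cc(OCc5ccccc5)c(OCc5ccccc5)c(OCc5ccccc5)c1)O2 | intermediate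
10 | [4,6-bis(benzyloxy)-2-(TBSO)phenyl](ArD)methanol, carbinol epimers | CC(C)(C)[Si](C)(C)Oc1cc(OCc5ccccc5)cc(OCc5ccccc5)c1C(O)c1c(OCc5ccccc5)c(Br)c2c(c1OCc5ccccc5)C[C@H](OCc5ccccc5)[C@@H](c1cc(OCc5ccccc5)c(OCc5ccccc5)c(OCc5ccccc5)c1)O2 | intermediate
11 | 2-[ArD(hydroxy)methyl]-3,5-bis(benzyloxy)phenol, carbinol epimers (not isolated) | Oc1cc(OCc5ccccc5)cc(OCc5ccccc5)c1C(O)c1c(OCc5ccccc5)c(Br)c2c(c1OCc5ccccc5)C[C@H](OCc5ccccc5)[C@@H](c1cc(OCc5ccccc5)c(OCc5ccccc5)c(OCc5ccccc5)c1)O2 | intermediate
12 | 2-[ArD(4-methylphenylsulfonyl)methyl]-3,5-bis(benzyloxy)phenol, sulfone-carbon epimers | Oc1cc(OCc5ccccc5)cc(OCc5ccccc5)c1C(S(=O)(=O)c3ccc(C)cc3)c1c(OCc5ccccc5)c(Br)c2c(c1OCc5ccccc5)C[C@H](OCc5ccccc5)[C@@H](c1cc(OCc5ccccc5)c(OCc5ccccc5)c(OCc5ccccc5)c1)O2 | intermediate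
13 | benzyloxyacetyl chloride | O=C(Cl)COCc1ccccc1 | starting material
14 | 3,5-bis(benzyloxy)-6-(ArD-methylidene)cyclohexa-2,4-dien-1-one, ring A ortho-quinone methide (not isolated) | O=C1C=C(OCc5ccccc5)C=C(OCc5ccccc5)C1=Cc1c(OCc5ccccc5)c(Br)c2c(c1OCc5ccccc5)C[C@H](OCc5ccccc5)[C@@H](c1cc(OCc5ccccc5)c(OCc5ccccc5)c(OCc5ccccc5)c1)O2 | intermediate
15 | (Z)-2-benzyloxy-1-oxidoethenyl isothiouronium zwitterion of (2S,3R)-HyperBTM (not isolated) | CC(C)[C@@H]1CN2c3ccccc3SC2=[N+](/C([O-])=C/OCc2ccccc2)[C@@H]1c1ccccc1 | intermediate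
16 | (3S,4S)-3,5,7-tris(benzyloxy)-4-ArD-chroman-2-one, 3,4-trans | C(c5ccccc5)Oc1cc(OCc5ccccc5)c2c(c1)OC(=O)[C@@H](OCc5ccccc5)[C@@H]2c1c(OCc5ccccc5)c(Br)c2c(c1OCc5ccccc5)C[C@H](OCc5ccccc5)[C@@H](c1cc(OCc5ccccc5)c(OCc5ccccc5)c(OCc5ccccc5)c1)O2 | intermediate
17 | 5-bromo-1,2,3-tris(benzyloxy)benzene | Brc1cc(OCc2ccccc2)c(OCc2ccccc2)c(OCc2ccccc2)c1 | starting material
18 | 3,4,5-tris(benzyloxy)phenylmagnesium bromide (not isolated) | Br[Mg]c1cc(OCc2ccccc2)c(OCc2ccccc2)c(OCc2ccccc2)c1 | intermediate
19 | (3S,4S)-3,5,7-tris(benzyloxy)-2-[3,4,5-tris(benzyloxy)phenyl]-4-ArD-chroman-2-ol, C2 epimers | C(c5ccccc5)Oc1cc(OCc5ccccc5)c2c(c1)OC(O)(c1cc(OCc5ccccc5)c(OCc5ccccc5)c(OCc5ccccc5)c1)[C@@H](OCc5ccccc5)[C@@H]2c1c(OCc5ccccc5)c(Br)c2c(c1OCc5ccccc5)C[C@H](OCc5ccccc5)[C@@H](c1cc(OCc5ccccc5)c(OCc5ccccc5)c(OCc5ccccc5)c1)O2 | intermediate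
20 | (2R,3S,4S)-3,5,7-tris(benzyloxy)-2-[3,4,5-tris(benzyloxy)phenyl]-4-ArD-chroman (dodeca-O-benzyl-8'-bromo dimer) | C(c5ccccc5)Oc1cc(OCc5ccccc5)c2c(c1)O[C@H](c1cc(OCc5ccccc5)c(OCc5ccccc5)c(OCc5ccccc5)c1)[C@@H](OCc5ccccc5)[C@@H]2c1c(OCc5ccccc5)c(Br)c2c(c1OCc5ccccc5)C[C@H](OCc5ccccc5)[C@@H](c1cc(OCc5ccccc5)c(OCc5ccccc5)c(OCc5ccccc5)c1)O2 | intermediate
21 | target | Oc1cc(O)c2c(c1)O[C@H](c1cc(O)c(O)c(O)c1)[C@@H](O)[C@@H]2c1c(O)cc2c(c1O)C[C@H](O)[C@@H](c1cc(O)c(O)c(O)c1)O2 | target

**Totals:** 12 steps. The longest linear sequence is 10 steps (steps 1–4 and 7–12, from (+)-gallocatechin).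

**Steps most likely to fail**

1. **Step 9.**
   - Conjugate addition to a donor-stabilised methide flanked by four ortho substituents may be slow.
   - The alkoxy enolate may be consumed by self-condensation.
   - The C5 benzyloxy group may let the exocyclic C4a=C4 bond isomerise, which would erode control over the methide face and hence the 3,4-trans selectivity.
   - The fallback gives up the methide and uses the known Lewis-acid coupling of a C4-activated flavan-3-ol with a halogen-capped nucleophile.
   - It sets out from 3 and 4. Compound 3 is oxidised at the benzylic C4 position with DDQ in CH2Cl2 in the presence of 2-ethoxyethanol to hexa-O-benzyl-4-(2-ethoxyethoxy)gallocatechin F1 (C4 epimers, the centre being lost on ionisation).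
   - F1 is then ionised with Me3SiOTf in CH2Cl2 at −78 °C in the presence of an excess of 4. With C8' blocked, 4 can react only at C6', and it approaches the C4 cation anti to the C3 benzyloxy group.
   - The sequence comes back to the route at 20.

2. **Step 10.**
   - The tetrahedral intermediate carries an aryloxide leaving group and may collapse early, opening the way to a second addition.
   - Deprotonation at C3 with ketene formation would scramble C3.
   - The fallback sets out from 16, which is opened with Me(MeO)NH·HCl and AlMe3 (CH2Cl2, 0 °C) to the ring-opened phenolic Weinreb amide F2.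
   - The chelated adduct of F2 with 2.5 equivalents of Grignard reagent 18 (the first equivalent deprotonates the phenol) cannot add twice. On work-up it releases the hydroxy ketone, which closes to the lactol.
   - The route is rejoined at 19.

3. **Step 11.**
   - The oxocarbenium ion may lose H3 to give the flav-2-ene, with loss of C3 configuration.
   - Hydride delivery may lack facial selectivity.
   - The Lewis acid may start acidolysis of the C4–C6' bond.
   - The fallback separates reduction from ring closure. It sets out from 19, whose open hydroxy ketone form is reduced with NaBH4 (THF/MeOH, 0 °C) to the ring-opened C2 benzylic alcohol F3 (C2 epimers).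
   - A catalytic amount of camphorsulfonic acid in CH2Cl2 at 0 °C then closes O1 onto the benzylic cation stabilised by ring B. This is the known acid-catalysed cyclisation of 1-aryl-3-(2-hydroxyaryl)propane-1,2-diol derivatives, which favours the 2,3-trans flavan with ring B equatorial.
   - The route is rejoined at 20.

**Further compounds**
F1 | step 9 | hexa-O-benzyl-4-(2-ethoxyethoxy)gallocatechin (C4 epimers) | c1c(OCc5ccccc5)cc2c(c1OCc5ccccc5)C(OCCOCC)[C@H](OCc5ccccc5)[C@@H](c1cc(OCc5ccccc5)c(OCc5ccccc5)c(OCc5ccccc5)c1)O2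
F2 | step 10 | ring-opened phenolic Weinreb amide, 3-ArD-2-benzyloxy-3-[2,4-bis(benzyloxy)-6-hydroxyphenyl]-N-methoxy-N-methylpropanamide with C3 and C4 as in 16 | Oc1cc(OCc5ccccc5)cc(OCc5ccccc5)c1[C@@H](c1c(OCc5ccccc5)c(Br)c2c(c1OCc5ccccc5)C[C@H](OCc5ccccc5)[C@@H](c1cc(OCc5ccccc5)c(OCc5ccccc5)c(OCc5ccccc5)c1)O2)[C@H](OCc5ccccc5)C(=O)N(C)OC
F3 | step 11 | ring-opened C2 benzylic alcohol, 3-ArD-2-benzyloxy-3-[2,4-bis(benzyloxy)-6-hydroxyphenyl]-1-[3,4,5-tris(benzyloxy)phenyl]propan-1-ol (C2 epimers, C3 and C4 as in 16) | Oc1cc(OCc5ccccc5)cc(OCc5ccccc5)c1[C@@H](c1c(OCc5ccccc5)c(Br)c2c(c1OCc5ccccc5)C[C@H](OCc5ccccc5)[C@@H](c1cc(OCc5ccccc5)c(OCc5ccccc5)c(OCc5ccccc5)c1)O2)[C@H](OCc5ccccc5)C(O)c1cc(OCc5ccccc5)c(OCc5ccccc5)c(OCc5ccccc5)c1
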